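**Plan**
1. Numbering: the core carbons C1–C11 follow the target SMILES after the angelate. C1 is CH–O-angeloyl, C2 is CH2, C3 is CH–O-tigloyl, C4 is CMe2, C7 is C=O, C8=C9 is the enone alkene, C11 is C–CH3. The cyclobutane is C5, C6, C11, C10. Ring A holds C1–C5 and C11; ring B is the enone ring C6–C11.
2. Enabling feature: in the seven-membered ring A, the gem-dimethyl carbon C4 lies between carbinol carbon C3 and cyclobutane carbon C5. Removing C4 leaves a six-membered ring A with an isopropenyl carbinol at C3.
3. Cuts, in order: both ester C–O bonds; C4–C5 (semipinacol); C3–C4 (isopropenyl addition); C1–O (conjugate borylation); C5–C6 (enolate alkylation); C6–C11 and C9–C10 (Diels–Alder).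
4. Forward: ring B is annulated onto a quinone that becomes ring A (cis-decalin). C5–C6 closure gives the cyclobutane. The bromonium-triggered shift enlarges ring A from six to seven members. The esters come last.
5. Stereochemistry: C10 and C11 come from the chiral titanium Diels–Alder catalyst. C5 and C6 follow from them (convex hydride, Appel inversion, SN2 closure). C1 comes from the chiral copper boryl catalyst and C3 from O1-directed hydride transfer. The alkene geometries come from tiglic and angelic acid.

Key step: step 14

Assumption: the (R)-BINOL titanium catalyst (step 2) and the ferrocenyl diphosphine (step 9) are taken to give the absolute sense drawn. Both ligands are sold in both mirror-image forms, so the other form would be used if the sense proved opposite.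

Step 1
Reactants: 1 (E)-pent-3-en-2-one
Product: 2 (E)-2-(tert-butyldimethylsilyloxy)penta-1,3-diene
Conditions: TBSOTf, Et3N, Et2O, 0 °C
Reagents that add atoms: tert-butyldimethylsilyl triflate, CC(C)(C)[Si](C)(C)OS(=O)(=O)C(F)(F)F
Why: Silyl enol ether formation by soft enolisation: the amine removes a proton from the acetyl CH3 of the silyl-activated ketone, which gives the cross-conjugated 2-silyloxydiene and leaves the E alkene untouched.

Step 2
Reactants: 2 (E)-2-(tert-butyldimethylsilyloxy)penta-1,3-diene; 3 2-methoxy-5-methyl-1,4-benzoquinone
Product: 4 cis-decalin enedione (ring A C1(=O)–C2H=C3(OMe)–C5(=O); ring B C6H2–C7(OTBS)=C8H–C9H(CH3); C11 CH3 cis to C10 H; C9 CH3 trans to C10 H)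
Conditions: TiCl2(O-i-Pr)2 (30 mol %), (R)-BINOL (30 mol %), 4 Å MS, toluene, −60 → −10 °C
Reagents that add atoms: none
Why: Chiral titanium BINOLate-catalysed quinone Diels–Alder reaction: the methoxy group switches off its own double bond and, chelated together with the neighbouring C5 carbonyl, makes C11 the β-terminus that takes the nucleophilic CH2 end (C6) of the diene, endo addition gives the cis fusion, and the catalyst selects the quinone face and so fixes the absolute configuration of C10 and C11.

Step 3
Reactants: 4 cis-decalin enedione
Product: 5 C5 alcohol (hydroxyl on the ring B face; trans to C10 H)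
Conditions: NaBH4, CeCl3·7H2O, MeOH/CH2Cl2, −78 °C
Reagents that add atoms: none
Why: Luche reduction: C5 is the only electrophilic carbonyl (C1 is a vinylogous ester carbonyl beside quaternary C11 and C7 is masked as the silyl enol ether), and hydride arrives on the convex face that carries C10–H and the C11 methyl, so the hydroxyl ends on the face occupied by ring B.

Step 4
Reactants: 5 C5 alcohol
Product: 6 C5 bromide (bromine cis to C10 H)
Conditions: PPh3, CBr4, 2,6-lutidine, CH2Cl2, −20 → 0 °C
Reagents that add atoms: carbon tetrabromide, BrC(Br)(Br)Br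
Why: Appel reaction: bromide displaces the oxyphosphonium group by SN2 from the open convex face, which inverts C5 and puts the leaving group anti to C6, while SN2′ attack is disfavoured because C2 is the electron-rich α-carbon of the vinylogous ester.

Step 5
Reactants: 6 C5 bromide
Product: 7 bromo bis-enone (ring B now C7(=O)–C8H=C9(CH3))
Conditions: DDQ, 2,4,6-collidine, CH2Cl2, 0 °C → rt
Reagents that add atoms: none
Why: DDQ dehydrogenation of a silyl enol ether (the outcome of a Saegusa oxidation without palladium, which would ionise the allylic bromide): only C9 carries a removable hydrogen, so the C8=C9 enone forms, the C9 stereocentre is erased and C8 is blocked as a nucleophilic site.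

Step 6
Reactants: 7 bromo bis-enone
Product: 9 cage vinylogous ester enone (C5–C6 bond closed; tricyclo[4.4.0.0(2,7)]decadienedione core), via potassium enolate 8 (not isolated)
Conditions: KN(SiMe3)2 (1.05 equiv), THF, −78 → 0 °C
Reagents that add atoms: none
Why: Intramolecular enolate alkylation (4-enolexo-exo-tet), the closure known for pinane and tricyclo[4.4.0.0(2,7)]decane skeletons: kinetic deprotonation of the enone occurs at the α′-CH2 (C6), C6 is held axial over C5 in the cis-decalin and displaces the activated γ-bromide with inversion, so the configurations of C5 and C6 are dictated by C10 and C11.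

Step 7
Reactants: 9 cage vinylogous ester enone
Product: 11 cage enone alcohol (ring A C1H=C2H–C3(=O); C7 hydroxyl syn to the C11 bridge), via cage diol 10 (not isolated)
Conditions: i-Bu2AlH (3.5 equiv), CH2Cl2, −78 °C; then aq. oxalic acid, THF, 0 °C
Reagents that add atoms: water, O (supplies the C3 carbonyl oxygen; an equal amount of water leaves from C1)
Why: Stork–Danheiser-type reduction and hydrolysis: 1,2-reduction of the vinylogous ester followed by acid-induced loss of the C1 hydroxyl and of methanol transposes ring A to the C1=C2–C3=O enone, while the C7 carbonyl is reduced in the same operation from the face away from the C11 methyl, which masks the ring B enone as an allylic alcohol of immaterial configuration.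

Step 8
Reactants: 11 cage enone alcohol
Product: 12 O7 triethylsilyl ether
Conditions: TESCl, imidazole, DMF, 0 °C → rt
Reagents that add atoms: chlorotriethylsilane, CC[Si](Cl)(CC)CC
Why: Standard silylation; a triethylsilyl ether is chosen because it can later be removed beside the tert-butyldimethylsilyl ether on O1.

Step 9
Reactants: 12 O7 triethylsilyl ether
Product: 14 C1 β-hydroxy ketone (O1 on the face turned towards C6), via pinacol boronate 13 (not isolated)
Conditions: CuCl (5 mol %), NaO-t-Bu (7 mol %), (R)-1-[(S)-2-(diphenylphosphino)ferrocenyl]ethyldicyclohexylphosphine (6 mol %), B2pin2, MeOH, THF, rt; then NaBO3·4H2O, THF/H2O, rt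
Reagents that add atoms: bis(pinacolato)diboron, CC1(C)OB(OC1(C)C)B1OC(C)(C)C(C)(C)O1 (boron of 13); sodium perborate, [Na+].[Na+].O[B-]1(O)OO[B-](O)(O)OO1 (oxygen of 14)
Why: Copper-catalysed enantioselective conjugate borylation of a cyclic enone followed by oxidation with retention: the two faces of the ring A enone are related by the local mirror plane through C5, C11 and ring A and differ only in remote ring B substituents, so the chiral diphosphine alone places boron, and then oxygen, on the face turned towards C6, and any cage of the wrong absolute configuration is removed here as a diastereomer.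

Step 10
Reactants: 14 C1 β-hydroxy ketone
Product: 15 O1-TBS O7-TES ketone
Conditions: TBSOTf, 2,6-lutidine, CH2Cl2, −78 °C
Reagents that add atoms: tert-butyldimethylsilyl triflate, CC(C)(C)[Si](C)(C)OS(=O)(=O)C(F)(F)F
Why: Silylation with the triflate at low temperature protects the β-hydroxy ketone without a base strong enough to cause β-elimination.

Step 11
Reactants: 15 O1-TBS O7-TES ketone; 16 isopropenylmagnesium bromide
Product: 17 C3 isopropenyl carbinol (O7-TES; C3 hydroxyl cis to O1)
Conditions: CeCl3 (anhydrous), THF, −78 °C
Reagents that add atoms: isopropenylmagnesium bromide 16 (already counted under Reactants), C=C(C)[Mg]Br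
Why: Organocerium 1,2-addition: the weakly basic reagent adds to the hindered enolisable C3 ketone without enolisation or loss of the β-silyloxy group, attack anti to the C1 silyloxy group should give mainly the epimer drawn, and the C3 configuration is lost again in step 14.

Step 12
Reactants: 17 C3 isopropenyl carbinol (O7-TES)
Product: 18 C7 allylic alcohol
Conditions: PPTS (cat.), MeOH/CH2Cl2, 0 °C
Reagents that add atoms: none
Why: Selective solvolysis of the less hindered and more labile allylic triethylsilyl ether beside the neopentyl tert-butyldimethylsilyl ether.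

Step 13
Reactants: 18 C7 allylic alcohol
Product: 19 six-membered isopropenyl carbinol on the cage enone (O1-TBS)
Conditions: MnO2, CH2Cl2, rt
Reagents that add atoms: none
Why: Allylic alcohol oxidation with MnO2, as for verbenol to verbenone, touches neither the tertiary alcohol nor the isopropenyl group and renders C8=C9 electron-poor just before the bromination.

Step 14
Reactants: 19 six-membered isopropenyl carbinol on the cage enone; 20 N-bromosuccinimide
Product: 22 ring-expanded β-bromo ketone (seven-membered ring A; C4 bears CH3 and CH2Br), via bromonium ion 21 (not isolated)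
Conditions: NBS (1.1 equiv), propylene oxide, i-PrOH/CH2Cl2, −40 → 0 °C, dark
Reagents that add atoms: N-bromosuccinimide 20 (already counted under Reactants), O=C1CCC(=O)N1Br
Why: NBS delivers Br+ to the terminal CH2 of the electron-rich 1,1-disubstituted alkene, positive charge builds on C4, and the C3–C5 σ-bond aligned anti to the C4–Br bridge shifts to C4 while the hydroxyl oxygen becomes the C3 carbonyl and its proton ends on succinimide. This is the halonium-induced semipinacol ring expansion known for 1-alkenylcycloalkanols, which gives β-halo ketones with an α-quaternary carbon. Ring A is not closed end to end but enlarged from six to seven members by insertion of C4 between C3 and C5 (1,2-alkyl shift), helped by relief of strain in the cyclobutane that is bridged twice by three carbons. The only new stereocentre, C4, is set by the anti relation of migrating bond and bromonium but is erased in step 17, so either C4 epimer and either C3 epimer of 19 serves, and C5 migrates with retention so that C5, C6, C10 and C11 stay untouched. Selectivity for the isopropenyl group is secured by having C8=C9 conjugated to the C7 carbonyl, and migration of C5 rather than C2 by its higher substitution and by inductive deactivation of C2 through the C1 silyloxy group. Propylene oxide traps adventitious HBr so that the tertiary allylic alcohol does not ionise.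

Step 15
Reactants: 22 ring-expanded β-bromo ketone
Product: 23 C1 hydroxy β-bromo ketone
Conditions: HF·pyridine, THF, 0 °C
Reagents that add atoms: none
Why: Acidic fluoride desilylation frees O1 without the basic conditions that would trigger β-elimination or retro-aldol cleavage.

Step 16
Reactants: 23 C1 hydroxy β-bromo ketone; 24 acetaldehyde
Product: 26 O1 acetate C3 alcohol (O3 anti to O1), via hemiacetal 25 (not isolated)
Conditions: SmI2 (30 mol %, premixed with MeCHO), MeCHO (10 equiv), THF, −10 °C
Reagents that add atoms: acetaldehyde 24 (already counted under Reactants), CC=O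
Why: Evans–Tishchenko reduction: the hemiacetal formed on O1 hands its hydride to C3 inside a chelate of trivalent samarium from the face that carries O1, so the new C3 hydroxyl is anti to O1 and O1 leaves the step as its acetate, which tells the two oxygens apart; the ketone is reduced before debromination so that no β-keto radical prone to acyl shift can arise.

Step 17
Reactants: 26 O1 acetate C3 alcohol
Product: 27 gem-dimethyl O1 acetate C3 alcohol
Conditions: Bu3SnH, AIBN (cat.), toluene, 80 °C
Reagents that add atoms: none
Why: Tin hydride radical chain reduction of the neopentyl bromide turns CH2Br into the second C4 methyl and removes the C4 stereocentre; the primary radical cannot reach C8=C9, because C4 and C9 sit on opposite faces of the cyclobutane.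

Step 18
Reactants: 27 gem-dimethyl O1 acetate C3 alcohol; 28 tiglic acid
Product: 29 O1 acetate O3 tiglate
Conditions: 2,4,6-trichlorobenzoyl chloride, Et3N, toluene, rt; then 27, DMAP, 60 °C
Reagents that add atoms: tiglic acid 28 (already counted under Reactants), C/C=C(\C)C(=O)O
Why: Yamaguchi esterification acylates the hindered neopentyl C3 alcohol, the E acid is configurationally stable to DMAP, and the trans-1,3 placement of O1 and O3 on ring A opposes acetyl migration.

Step 19
Reactants: 29 O1 acetate O3 tiglate
Product: 30 C1 alcohol O3 tiglate
Conditions: K2CO3 (cat.), MeOH, 0 °C → rt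
Reagents that add atoms: none
Why: Chemoselective transesterification: the acetate carbonyl is far more electrophilic than the α-branched conjugated tiglate carbonyl, and the β,β-disubstituted enone does not take up methoxide.

Step 20
Reactants: 30 C1 alcohol O3 tiglate; 31 angelic acid
Product: 32 target CNP0236543.2
Conditions: 2,4,6-trichlorobenzoyl chloride, Et3N, toluene, rt; then 30, 80 °C (no DMAP)
Reagents that add atoms: angelic acid 31 (already counted under Reactants), C/C=C(/C)C(=O)O
Why: Mixed-anhydride acylation of Yamaguchi type without a nucleophilic catalyst, the conditions under which angelates are formed without addition–elimination isomerisation to tiglates, so the Z geometry is carried over from the acid.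

**Compound list**
1 | (E)-pent-3-en-2-one | C/C=C/C(C)=O | starting material
2 | (E)-2-(tert-butyldimethylsilyloxy)penta-1,3-diene | C=C(O[Si](C)(C)C(C)(C)C)/C=C/C | intermediate
3 | 2-methoxy-5-methyl-1,4-benzoquinone | COC1=CC(=O)C(C)=CC1=O | starting material
4 | cis-decalin enedione (Diels–Alder adduct) | COC1=CC(=O)[C@@]2(C)CC(O[Si](C)(C)C(C)(C)C)=C[C@@H](C)[C@H]2C1=O | intermediate
5 | C5 alcohol | COC1=CC(=O)[C@@]2(C)CC(O[Si](C)(C)C(C)(C)C)=C[C@@H](C)[C@H]2[C@H]1O | intermediate
6 | C5 bromide | COC1=CC(=O)[C@@]2(C)CC(O[Si](C)(C)C(C)(C)C)=C[C@@H](C)[C@H]2[C@@H]1Br | intermediate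
7 | bromo bis-enone | COC1=CC(=O)[C@@]2(C)CC(=O)C=C(C)[C@H]2[C@@H]1Br | intermediate
8 | potassium C6=C7 enolate of 7 | COC1=CC(=O)[C@@]2(C)C=C([O-])C=C(C)[C@H]2[C@@H]1Br.[K+] | intermediate
9 | cage vinylogous ester enone | O=C1C=C(OC)[C@@H]2[C@H]3C(=O)C=C(C)[C@@H]2[C@]31C | intermediate
10 | cage diol (C1 epimers) | OC1C=C(OC)[C@@H]2[C@H]3[C@H](O)C=C(C)[C@@H]2[C@]31C | intermediate
11 | cage enone alcohol | C1=CC(=O)[C@@H]2[C@H]3[C@H](O)C=C(C)[C@@H]2[C@]31C | intermediate
12 | O7 triethylsilyl ether | C1=CC(=O)[C@@H]2[C@H]3[C@H](O[Si](CC)(CC)CC)C=C(C)[C@@H]2[C@]31C | intermediate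
13 | C1 pinacol boronate | CC1(C)OB(OC1(C)C)[C@@H]1CC(=O)[C@@H]2[C@H]3[C@H](O[Si](CC)(CC)CC)C=C(C)[C@@H]2[C@]31C | intermediate
14 | C1 β-hydroxy ketone | O[C@@H]1CC(=O)[C@@H]2[C@H]3[C@H](O[Si](CC)(CC)CC)C=C(C)[C@@H]2[C@]31C | intermediate
15 | O1-TBS O7-TES ketone | CC(C)(C)[Si](C)(C)O[C@@H]1CC(=O)[C@@H]2[C@H]3[C@H](O[Si](CC)(CC)CC)C=C(C)[C@@H]2[C@]31C | intermediate
16 | isopropenylmagnesium bromide | C=C(C)[Mg]Br | starting material
17 | C3 isopropenyl carbinol (O7-TES) | CC(C)(C)[Si](C)(C)O[C@@H]1C[C@@](O)(C(C)=C)[C@@H]2[C@H]3[C@H](O[Si](CC)(CC)CC)C=C(C)[C@@H]2[C@]31C | intermediate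
18 | C7 allylic alcohol | CC(C)(C)[Si](C)(C)O[C@@H]1C[C@@](O)(C(C)=C)[C@@H]2[C@H]3[C@H](O)C=C(C)[C@@H]2[C@]31C | intermediate
19 | six-membered isopropenyl carbinol on the cage enone | CC(C)(C)[Si](C)(C)O[C@@H]1C[C@@](O)(C(C)=C)[C@@H]2[C@H]3C(=O)C=C(C)[C@@H]2[C@]31C | intermediate
20 | N-bromosuccinimide | O=C1CCC(=O)N1Br | starting material
21 | bromonium ion of 19 | CC(C)(C)[Si](C)(C)O[C@@H]1C[C@@](O)([C@@]4(C)C[Br+]4)[C@@H]2[C@H]3C(=O)C=C(C)[C@@H]2[C@]31C | intermediate
22 | ring-expanded β-bromo ketone | CC(C)(C)[Si](C)(C)O[C@@H]1CC(=O)[C@](C)(CBr)[C@@H]2[C@H]3C(=O)C=C(C)[C@@H]2[C@]31C | intermediate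
23 | C1 hydroxy β-bromo ketone | O[C@@H]1CC(=O)[C@](C)(CBr)[C@@H]2[C@H]3C(=O)C=C(C)[C@@H]2[C@]31C | intermediate
24 | acetaldehyde | CC=O | starting material
25 | O1 hemiacetal with acetaldehyde | CC(O)O[C@@H]1CC(=O)[C@](C)(CBr)[C@@H]2[C@H]3C(=O)C=C(C)[C@@H]2[C@]31C | intermediate
26 | O1 acetate C3 alcohol (bromide) | CC(=O)O[C@@H]1C[C@@H](O)[C@](C)(CBr)[C@@H]2[C@H]3C(=O)C=C(C)[C@@H]2[C@]31C | intermediate
27 | gem-dimethyl O1 acetate C3 alcohol | CC(=O)O[C@@H]1C[C@@H](O)C(C)(C)[C@@H]2[C@H]3C(=O)C=C(C)[C@@H]2[C@]31C | intermediate
28 | tiglic acid | C/C=C(\C)C(=O)O | starting material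
29 | O1 acetate O3 tiglate | CC(=O)O[C@@H]1C[C@@H](OC(=O)/C(C)=C/C)C(C)(C)[C@@H]2[C@H]3C(=O)C=C(C)[C@@H]2[C@]31C | intermediate
30 | C1 alcohol O3 tiglate | O[C@@H]1C[C@@H](OC(=O)/C(C)=C/C)C(C)(C)[C@@H]2[C@H]3C(=O)C=C(C)[C@@H]2[C@]31C | intermediate
31 | angelic acid | C/C=C(/C)C(=O)O | starting material
32 | CNP0236543.2 | C/C=C(/C)C(=O)O[C@@H]1C[C@@H](OC(=O)/C(C)=C/C)C(C)(C)[C@@H]2[C@H]3C(=O)C=C(C)[C@@H]2[C@]31C | target

**Step count**
Total step count: 20. Longest linear sequence: 20.

**Steps most likely to fail**

Step 6 (cyclobutane closure). Four-membered ring formation is slow. Two processes may outrun it. In the first, a proton moves from the vinylogous C10–H to the kinetic enolate and bromide is then lost. In the second, C6 attacks C3 of the vinylogous ester in a conjugate sense.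

The fallback separates enolate formation from ring closure and uses silyl enol ether alkylation instead of direct deprotonation. It sets out from 7. LiN(i-Pr)2 with Me3SiCl already present at −78 °C traps the α′-enolate at once as the cross-conjugated trimethylsilyl dienol ether F1, which is isolated. Bu4N[Ph3SiF2] in THF then releases the amine-free, regiodefined enolate. With no proton shuttle present, this enolate should displace the bromide and return to the route at 9.

Step 14 (semipinacol expansion). Three processes may compete with the C5 shift. The tertiary hydroxyl may capture the bromonium ion and give a bromomethyl oxirane. C2 may migrate in place of C5. Allylic bromination may also occur.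

The fallback keeps the C3 to C4 shift of C5 but triggers it from an epoxide. It sets out from 19. Hydroxyl-directed epoxidation (VO(acac)2, t-BuOOH, CH2Cl2) gives the 2,3-epoxy alcohol F2. ZnBr2 in CH2Cl2 then opens the C4–O bond with migration of C5 (semipinacol rearrangement of a 2,3-epoxy alcohol) to give the hydroxymethyl ketone F3. An Appel bromination (PPh3, CBr4) converts F3 into 22, where the route is rejoined.

Step 2 (asymmetric Diels–Alder reaction). Facial or regiochemical control may be poor when the quaternary C11 is formed on the methyl-bearing quinone double bond.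

The fallback replaces catalysis by resolution and sets out from 2 and 3.
- Heating in toluene without a catalyst gives 4 together with its mirror image F4. The orientation is governed by the more electron-poor C5 carbonyl.
- Luche reduction gives 5 together with its mirror image F5.
- Esterification with (S)-O-methylmandelic acid (DCC, DMAP) gives the ester of 5, F6, and the ester of F5, F7. These are separated by chromatography or crystallisation.
- K2CO3 in MeOH cleaves F6 and returns to the route at 5.

**Further compounds**
F1 | step 6 | cross-conjugated trimethylsilyl dienol ether of 7 | COC1=CC(=O)[C@@]2(C)C=C(O[Si](C)(C)C)C=C(C)[C@H]2[C@@H]1Br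
F2 | step 14 | 2,3-epoxy alcohol from 19 (either C4 epimer serves) | CC(C)(C)[Si](C)(C)O[C@@H]1C[C@@](O)([C@@]4(C)CO4)[C@@H]2[C@H]3C(=O)C=C(C)[C@@H]2[C@]31C
F3 | step 14 | ring-expanded hydroxymethyl ketone | CC(C)(C)[Si](C)(C)O[C@@H]1CC(=O)[C@](C)(CO)[C@@H]2[C@H]3C(=O)C=C(C)[C@@H]2[C@]31C
F4 | step 2 | mirror image of 4 | COC1=CC(=O)[C@]2(C)CC(O[Si](C)(C)C(C)(C)C)=C[C@H](C)[C@@H]2C1=O
F5 | step 2 | mirror image of 5 | COC1=CC(=O)[C@]2(C)CC(O[Si](C)(C)C(C)(C)C)=C[C@H](C)[C@@H]2[C@@H]1O
F6 | step 2 | (S)-O-methylmandelate of 5 | COC1=CC(=O)[C@@]2(C)CC(O[Si](C)(C)C(C)(C)C)=C[C@@H](C)[C@H]2[C@H]1OC(=O)[C@@H](OC)c1ccccc1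
F7 | step 2 | (S)-O-methylmandelate of F5 | COC1=CC(=O)[C@]2(C)CC(O[Si](C)(C)C(C)(C)C)=C[C@H](C)[C@@H]2[C@@H]1OC(=O)[C@@H](OC)c1ccccc1
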